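The route cuts ring A between its methylidene-bearing carbon and the neighbouring methine that carries the side chain. This C(=CH2)–CH pair, flanked by the CMe2 carbon and the carbinol carbon, is the imprint of an alkyne adding to an alkene. One palladium-hydride cycloisomerisation of an acyclic keto-enyne (terminal alkyne, two CH2 groups, ketone, CMe2, (E)-allylic silyl ether) closes ring A and creates the exocyclic alkene. The same step sets the methine centre under ligand control and delivers the side-chain stub as a silyl enol ether. Ketone reduction, growth of the stub to an (E)-iodoalkene and a B-alkyl Suzuki–Miyaura coupling with an (R)-2-vinylchroman finish the target.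

Key step: step 5

Reading of the target: in ring A the carbinol carbon is R and the side-chain methine is R, so hydroxyl and side chain are trans (axial OH when the chain is equatorial). Chroman C2 is S and the chain alkene is E.

Assumption: the sense of induction in the ligand-controlled step 18 is assigned by analogy; both antipodes of its ligand are commercial, so the other antipode would be taken if a first run shows the opposite sense. Both antipodes of the ligand in step 5 are also commercial, and the one that gives the (3R) product is used, as checked in a first run.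

Step 1
Reactants: 1 2,2-dimethylbut-3-enoic acid
Product: 2 N-methoxy-N,2,2-trimethylbut-3-enamide
Conditions: MeNH(OMe)·HCl, EDC·HCl, DMAP (cat.), Et3N, CH2Cl2, 0 °C to rt
Reagents that add atoms: N,O-dimethylhydroxylamine hydrochloride, CNOC.Cl
Why: Carbodiimide-mediated amide coupling gives the Weinreb amide, which will later stop organometallic addition at the ketone stage, and no stereocentre is involved.

Step 2
Reactants: 2 N-methoxy-N,2,2-trimethylbut-3-enamide; 3 tert-butyl(dimethyl)(prop-2-en-1-yloxy)silane
Product: 4 (3E)-5-(tert-butyldimethylsilyloxy)-N-methoxy-N,2,2-trimethylpent-3-enamide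
Conditions: 3 (3 equiv), second-generation Hoveyda–Grubbs catalyst RuCl2(H2IMes)(=CH-C6H4-2-Oi-Pr) (5 mol %), 1,4-benzoquinone (10 mol %), CH2Cl2, 40 °C
Reagents that add atoms: none
Why: Olefin cross-metathesis between a slow, non-dimerising vinyl group on a quaternary carbon and an excess of a fast-reacting allyl ether should favour the cross product, and the bulk of the quaternary carbon enforces the (E)-alkene.

Step 3
Reactants: 4 (3E)-5-(tert-butyldimethylsilyloxy)-N-methoxy-N,2,2-trimethylpent-3-enamide; 5 (4-bromobut-1-yn-1-yl)trimethylsilane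
Product: 7 (7E)-9-(tert-butyldimethylsilyloxy)-6,6-dimethyl-1-(trimethylsilyl)non-7-en-1-yn-5-one, via Grignard reagent 6 (not isolated)
Conditions: 5, Mg, THF, rt to 40 °C; then 4, THF, 0 °C to rt; aq NH4Cl
Reagents that add atoms: none
Why: Grignard addition to a Weinreb amide stops at the chelated tetrahedral adduct, so only the ketone is released on work-up, and the C-silyl group keeps the acetylenic position free of an acidic hydrogen.

Step 4
Reactants: 7 (7E)-9-(tert-butyldimethylsilyloxy)-6,6-dimethyl-1-(trimethylsilyl)non-7-en-1-yn-5-one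
Product: 8 (7E)-9-(tert-butyldimethylsilyloxy)-6,6-dimethylnon-7-en-1-yn-5-one
Conditions: K2CO3 (cat.), MeOH, 0 °C to rt
Reagents that add atoms: none
Why: Base-catalysed methanolysis cleaves the C(sp)–Si bond selectively, while the alkyl silyl ether is inert and the quaternary C6 blocks migration of the alkene into conjugation.

Step 5
Reactants: 8 (7E)-9-(tert-butyldimethylsilyloxy)-6,6-dimethylnon-7-en-1-yn-5-one
Product: 9 (3R)-3-[(E)-2-(tert-butyldimethylsilyloxy)ethenyl]-2,2-dimethyl-4-methylidenecyclohexan-1-one
Conditions: Pd(OCOCF3)2 (5 mol %) and SEGPHOS (10 mol %, the enantiomer that delivers 3R) premixed, toluene, 80 °C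
Reagents that add atoms: none
Why: Proposed new method: a (bisphosphine)palladium hydride of divalent palladium, formed in situ from Pd(OCOCF3)2 and the ligand, should add across the terminal alkyne of 8 with palladium on C2, so that C1 becomes the =CH2 group; the alkenylpalladium then inserts the C7=C8 bond syn, and β-hydride loss from C9 returns the hydride and frees the silyl enol ether. The closest known reaction type is the palladium-catalysed Alder-ene cycloisomerisation of enynes, which is enantioselective with BINAP- and SEGPHOS-type ligands for 1,6-enynes and for aniline-tethered 1,7-enynes but has not been shown for an all-carbon 1,7-enyne bearing a terminal alkyne. Ring A closes in a 6-exo-trig mode through the new C2–C7 bond, helped by the gem-dimethyl group at C6 and the sp2 ketone carbon C5, which compress the tether. The single new stereocentre (C7, the ring methine, R) is fixed in the insertion step by the C2-symmetric ligand, which tells the two faces of the (E)-alkene apart, and no other stereocentre is present to oppose it. The step needs β-hydride loss toward C9 and not toward the C7 methine, which the oxygen-activated C9–H bonds secure, and it needs the ketone oxygen to stay off the alkyne, which premixing metal and ligand (no ligand-free divalent palladium) is meant to secure.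

Step 6
Reactants: 9 (3R)-3-[(E)-2-(tert-butyldimethylsilyloxy)ethenyl]-2,2-dimethyl-4-methylidenecyclohexan-1-one
Product: 10 (1R,3R)-3-[(E)-2-(tert-butyldimethylsilyloxy)ethenyl]-2,2-dimethyl-4-methylidenecyclohexan-1-ol
Conditions: LiBH(s-Bu)3, THF, −78 °C; aq NH4Cl
Reagents that add atoms: none
Why: Hydride reduction under steric approach control: with the C3 side chain equatorial the bulky trialkylborohydride should reach C1 from the equatorial direction and give the axial (1R)-hydroxyl trans to the side chain, as is usual for 2,2-dimethylcyclohexanones.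

Step 7
Reactants: 10 (1R,3R)-3-[(E)-2-(tert-butyldimethylsilyloxy)ethenyl]-2,2-dimethyl-4-methylidenecyclohexan-1-ol
Product: 11 tert-butyl{(E)-2-[(1R,3R)-3-(tert-butyldimethylsilyloxy)-2,2-dimethyl-6-methylidenecyclohexyl]ethenyloxy}dimethylsilane
Conditions: TBSOTf, 2,6-lutidine, CH2Cl2, 0 °C
Reagents that add atoms: tert-butyldimethylsilyl trifluoromethanesulfonate, CC(C)(C)[Si](C)(C)OS(=O)(=O)C(F)(F)F
Why: O-Silylation with the silyl triflate is the standard answer to a hindered secondary alcohol next to a quaternary carbon, and the buffered medium leaves the silyl enol ether untouched.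

Step 8
Reactants: 11 tert-butyl{(E)-2-[(1R,3R)-3-(tert-butyldimethylsilyloxy)-2,2-dimethyl-6-methylidenecyclohexyl]ethenyloxy}dimethylsilane
Product: 13 2-[(1R,3R)-3-(tert-butyldimethylsilyloxy)-2,2-dimethyl-6-methylidenecyclohexyl]ethan-1-ol, via aldehyde 12 (not isolated)
Conditions: Bu4NF (1.05 equiv), AcOH (1.1 equiv), THF, 0 °C; then NaBH4, MeOH, 0 °C
Reagents that add atoms: none
Why: Buffered fluoride cleaves the much more labile silyl enol ether in preference to the hindered secondary silyl ether, and borohydride reduction of the freed aldehyde in the same flask avoids handling it, neither stereocentre being at an enolisable position.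

Step 9
Reactants: 13 2-[(1R,3R)-3-(tert-butyldimethylsilyloxy)-2,2-dimethyl-6-methylidenecyclohexyl]ethan-1-ol
Product: 14 tert-butyl{[(1R,3R)-3-(2-iodoethyl)-2,2-dimethyl-4-methylidenecyclohexyl]oxy}dimethylsilane
Conditions: I2, PPh3, imidazole, CH2Cl2, 0 °C
Reagents that add atoms: iodine, II
Why: Appel-type iodination converts the unhindered primary alcohol by SN2 displacement under near-neutral conditions that spare the silyl ether and the exocyclic alkene.

Step 10
Reactants: 14 tert-butyl{[(1R,3R)-3-(2-iodoethyl)-2,2-dimethyl-4-methylidenecyclohexyl]oxy}dimethylsilane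
Product: 15 tert-butyl{[(1R,3R)-3-(but-3-yn-1-yl)-2,2-dimethyl-4-methylidenecyclohexyl]oxy}dimethylsilane
Conditions: LiC≡CH·H2NCH2CH2NH2, DMSO/THF, 0 °C to rt
Reagents that add atoms: lithium acetylide–ethane-1,2-diamine complex, [Li+].[C-]#C.NCCN
Why: SN2 alkylation of lithium acetylide by a primary iodide in a dipolar aprotic medium adds the two missing carbons directly as the terminal alkyne.

Step 11
Reactants: 15 tert-butyl{[(1R,3R)-3-(but-3-yn-1-yl)-2,2-dimethyl-4-methylidenecyclohexyl]oxy}dimethylsilane
Product: 17 tert-butyl{[(1R,3R)-3-[(3E)-4-iodo-3-methylbut-3-en-1-yl]-2,2-dimethyl-4-methylidenecyclohexyl]oxy}dimethylsilane, via alkenylalane 16 (not isolated)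
Conditions: Me3Al, Cp2ZrCl2 (0.25 equiv), CH2Cl2, 0 °C to rt; then I2, THF, −30 °C
Reagents that add atoms: trimethylaluminium, C[Al](C)C; iodine, II
Why: Negishi zirconium-catalysed carboalumination adds methyl and aluminium syn across the terminal alkyne with aluminium at the terminus, iodinolysis with retention gives the (E)-iodoalkene, and the 1,1-disubstituted ring alkene does not react under these conditions.

Step 12
Reactants: 18 2-methylbenzene-1,4-diol (methylhydroquinone)
Product: 19 2-methyl-4-(triisopropylsilyloxy)phenol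
Conditions: TIPSCl (1.0 equiv), imidazole, DMF, 0 °C
Reagents that add atoms: chlorotri(propan-2-yl)silane, CC(C)[Si](Cl)(C(C)C)C(C)C
Why: Sterically governed monosilylation with a bulky chlorosilane should pick the hydroxyl that has no ortho methyl group, and the resulting aryl TIPS ether tolerates the aqueous base of the later couplings.

Step 13
Reactants: 19 2-methyl-4-(triisopropylsilyloxy)phenol
Product: 20 2-hydroxy-3-methyl-5-(triisopropylsilyloxy)benzaldehyde
Conditions: MgCl2, Et3N, (CH2O)n, MeCN, 80 °C; dilute acid work-up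
Reagents that add atoms: paraformaldehyde (as formaldehyde), C=O
Why: Casnati–Skattebøl ortho-formylation through the magnesium phenoxide can only strike the one free ortho position, which fixes the 8-methyl/6-oxygen pattern of the chroman without regioisomers.

Step 14
Reactants: 20 2-hydroxy-3-methyl-5-(triisopropylsilyloxy)benzaldehyde
Product: 21 2-ethenyl-6-methyl-4-(triisopropylsilyloxy)phenol
Conditions: Ph3PCH3Br and KOt-Bu (2.5 equiv each), THF, 0 °C to rt
Reagents that add atoms: methyltriphenylphosphonium bromide, C[P+](c1ccccc1)(c1ccccc1)c1ccccc1.[Br-]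
Why: Wittig methylenation of salicylaldehydes works on the phenoxide when an extra equivalent of ylide is supplied, giving the 2-vinylphenol, which is used without storage.

Step 15
Reactants: 22 but-2-yn-1-ol
Product: 24 (2Z)-3-iodobut-2-en-1-ol, via cyclic alkenylaluminate 23 (not isolated)
Conditions: NaAlH2(OCH2CH2OMe)2, THF, 0 °C to rt; then I2, THF, −78 °C
Reagents that add atoms: iodine, II
Why: Alkoxide-directed trans-hydroalumination of the propargylic alcohol places aluminium on C3 in a five-membered ring, and iodinolysis with retention gives only the (Z)-iodoalkene.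

Step 16
Reactants: 21 2-ethenyl-6-methyl-4-(triisopropylsilyloxy)phenol; 24 (2Z)-3-iodobut-2-en-1-ol
Product: 26 2-[(3Z)-5-hydroxy-3-methylpent-3-en-1-yl]-6-methyl-4-(triisopropylsilyloxy)phenol, via bis-boryl adduct 25 (not isolated)
Conditions: 21, 9-BBN-H (2.2 equiv), THF, rt; then 24, PdCl2(dppf) (5 mol %), aq K3PO4, DMF, rt to 50 °C
Reagents that add atoms: none
Why: 9-BBN-H adds anti-Markovnikov to the styrene (one further equivalent is taken up by the phenol), and the B-alkyl Suzuki–Miyaura coupling replaces iodine with retention, so the (Z)-geometry of 24 is carried into 26.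

Step 17
Reactants: 26 2-[(3Z)-5-hydroxy-3-methylpent-3-en-1-yl]-6-methyl-4-(triisopropylsilyloxy)phenol
Product: 27 (2Z)-5-[2-hydroxy-3-methyl-5-(triisopropylsilyloxy)phenyl]-3-methylpent-2-en-1-yl methyl carbonate
Conditions: ClCO2Me (1.05 equiv), pyridine, CH2Cl2, −20 °C
Reagents that add atoms: methyl chloroformate, COC(=O)Cl
Why: Chemoselective O-acylation under weak-base conditions should take the unhindered primary allylic alcohol ahead of the 2,6-disubstituted phenol.

Step 18
Reactants: 27 (2Z)-5-[2-hydroxy-3-methyl-5-(triisopropylsilyloxy)phenyl]-3-methylpent-2-en-1-yl methyl carbonate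
Product: 28 {[(2R)-2-ethenyl-2,8-dimethyl-3,4-dihydro-2H-chromen-6-yl]oxy}tri(propan-2-yl)silane
Conditions: Pd2(dba)3·CHCl3 (2 mol %), (1S,2S)-N,N'-bis[2-(diphenylphosphanyl)benzoyl]cyclohexane-1,2-diamine (6 mol %), AcOH (1 equiv), CH2Cl2, rt
Reagents that add atoms: none
Why: Asymmetric Tsuji–Trost allylic etherification: zerovalent palladium ionises the carbonate, the phenol attacks the π-allyl complex 6-exo at its more substituted terminus, and the chiral pocket of the ligand selects the allyl face and so sets C2 as R, a reaction type established for 2-methyl-2-vinylchromans.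

Step 19
Reactants: 28 {[(2R)-2-ethenyl-2,8-dimethyl-3,4-dihydro-2H-chromen-6-yl]oxy}tri(propan-2-yl)silane; 17 tert-butyl{[(1R,3R)-3-[(3E)-4-iodo-3-methylbut-3-en-1-yl]-2,2-dimethyl-4-methylidenecyclohexyl]oxy}dimethylsilane
Product: 30 bis-silyl ether of the target (secondary O-TBS in ring A and phenolic O-TIPS; 1R,3R in ring A; 2S at the chroman; E alkene), via B-alkylborane 29 (not isolated)
Conditions: 28, 9-BBN-H (1.2 equiv), THF, rt; then aq K3PO4; then 17, PdCl2(dppf) (5 mol %), DMF, rt
Reagents that add atoms: none
Why: Hydroboration places boron on the terminal vinyl carbon, aqueous base destroys residual B–H before 17 is added so that its exocyclic alkene is safe, and the B-alkyl Suzuki–Miyaura coupling proceeds with retention at the (E)-iodoalkene without touching any stereocentre.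

Step 20
Reactants: 30 bis-silyl ether of the target
Product: 31 (2S)-2-{(3E)-6-[(1R,3R)-3-hydroxy-2,2-dimethyl-6-methylidenecyclohexyl]-4-methylhex-3-en-1-yl}-2,8-dimethyl-3,4-dihydro-2H-chromen-6-ol
Conditions: Bu4NF (excess), THF, 50 °C, under argon; aq NH4Cl
Reagents that add atoms: none
Why: Fluoride-induced desilylation removes the aryl TIPS ether at once and the hindered secondary TBS ether on warming, under non-acidic conditions that cannot move the exocyclic or the trisubstituted alkene.

Compound list
1 | 2,2-dimethylbut-3-enoic acid | C=CC(C)(C)C(=O)O | starting material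
2 | N-methoxy-N,2,2-trimethylbut-3-enamide | C=CC(C)(C)C(=O)N(C)OC | intermediate
3 | tert-butyl(dimethyl)(prop-2-en-1-yloxy)silane | C=CCO[Si](C)(C)C(C)(C)C | starting material
4 | (3E)-5-(tert-butyldimethylsilyloxy)-N-methoxy-N,2,2-trimethylpent-3-enamide | CON(C)C(=O)C(C)(C)/C=C/CO[Si](C)(C)C(C)(C)C | intermediate
5 | (4-bromobut-1-yn-1-yl)trimethylsilane | C[Si](C)(C)C#CCCBr | starting material
6 | [4-(trimethylsilyl)but-3-yn-1-yl]magnesium bromide | C[Si](C)(C)C#CCC[Mg]Br | intermediate
7 | (7E)-9-(tert-butyldimethylsilyloxy)-6,6-dimethyl-1-(trimethylsilyl)non-7-en-1-yn-5-one | C[Si](C)(C)C#CCCC(=O)C(C)(C)/C=C/CO[Si](C)(C)C(C)(C)C | intermediate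
8 | (7E)-9-(tert-butyldimethylsilyloxy)-6,6-dimethylnon-7-en-1-yn-5-one | C#CCCC(=O)C(C)(C)/C=C/CO[Si](C)(C)C(C)(C)C | intermediate
9 | (3R)-3-[(E)-2-(tert-butyldimethylsilyloxy)ethenyl]-2,2-dimethyl-4-methylidenecyclohexan-1-one | C=C1CCC(=O)C(C)(C)[C@@H]1/C=C/O[Si](C)(C)C(C)(C)C | intermediate
10 | (1R,3R)-3-[(E)-2-(tert-butyldimethylsilyloxy)ethenyl]-2,2-dimethyl-4-methylidenecyclohexan-1-ol | C=C1CC[C@@H](O)C(C)(C)[C@@H]1/C=C/O[Si](C)(C)C(C)(C)C | intermediate
11 | tert-butyl{(E)-2-[(1R,3R)-3-(tert-butyldimethylsilyloxy)-2,2-dimethyl-6-methylidenecyclohexyl]ethenyloxy}dimethylsilane | C=C1CC[C@@H](O[Si](C)(C)C(C)(C)C)C(C)(C)[C@@H]1/C=C/O[Si](C)(C)C(C)(C)C | intermediate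
12 | 2-[(1R,3R)-3-(tert-butyldimethylsilyloxy)-2,2-dimethyl-6-methylidenecyclohexyl]acetaldehyde | C=C1CC[C@@H](O[Si](C)(C)C(C)(C)C)C(C)(C)[C@@H]1CC=O | intermediate
13 | 2-[(1R,3R)-3-(tert-butyldimethylsilyloxy)-2,2-dimethyl-6-methylidenecyclohexyl]ethan-1-ol | C=C1CC[C@@H](O[Si](C)(C)C(C)(C)C)C(C)(C)[C@@H]1CCO | intermediate
14 | tert-butyl{[(1R,3R)-3-(2-iodoethyl)-2,2-dimethyl-4-methylidenecyclohexyl]oxy}dimethylsilane | C=C1CC[C@@H](O[Si](C)(C)C(C)(C)C)C(C)(C)[C@@H]1CCI | intermediate
15 | tert-butyl{[(1R,3R)-3-(but-3-yn-1-yl)-2,2-dimethyl-4-methylidenecyclohexyl]oxy}dimethylsilane | C=C1CC[C@@H](O[Si](C)(C)C(C)(C)C)C(C)(C)[C@@H]1CCC#C | intermediate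
16 | (E)-alkenyl(dimethyl)alane from syn methylalumination of 15 | C=C1CC[C@@H](O[Si](C)(C)C(C)(C)C)C(C)(C)[C@@H]1CC/C(C)=C/[Al](C)C | intermediate
17 | tert-butyl{[(1R,3R)-3-[(3E)-4-iodo-3-methylbut-3-en-1-yl]-2,2-dimethyl-4-methylidenecyclohexyl]oxy}dimethylsilane | C=C1CC[C@@H](O[Si](C)(C)C(C)(C)C)C(C)(C)[C@@H]1CC/C(C)=C/I | intermediate
18 | 2-methylbenzene-1,4-diol | Cc1cc(O)ccc1O | starting material
19 | 2-methyl-4-(triisopropylsilyloxy)phenol | Cc1cc(O[Si](C(C)C)(C(C)C)C(C)C)ccc1O | intermediate
20 | 2-hydroxy-3-methyl-5-(triisopropylsilyloxy)benzaldehyde | Cc1cc(O[Si](C(C)C)(C(C)C)C(C)C)cc(C=O)c1O | intermediate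
21 | 2-ethenyl-6-methyl-4-(triisopropylsilyloxy)phenol | C=Cc1cc(O[Si](C(C)C)(C(C)C)C(C)C)cc(C)c1O | intermediate
22 | but-2-yn-1-ol | CC#CCO | starting material
23 | sodium 2,2-bis(2-methoxyethoxy)-3-methyl-2,5-dihydro-1,2-oxaaluminol-2-uide | CC1=CCO[Al-]1(OCCOC)OCCOC.[Na+] | intermediate
24 | (2Z)-3-iodobut-2-en-1-ol | C/C(I)=C/CO | intermediate
25 | O,C-bis(9-borabicyclo[3.3.1]nonan-9-yl) adduct of 21 (aryl-O–B and aryl-CH2CH2–B) | Cc1cc(O[Si](C(C)C)(C(C)C)C(C)C)cc(CCB2C3CCCC2CCC3)c1OB1C2CCCC1CCC2 | intermediate
26 | 2-[(3Z)-5-hydroxy-3-methylpent-3-en-1-yl]-6-methyl-4-(triisopropylsilyloxy)phenol | C/C(CCc1cc(O[Si](C(C)C)(C(C)C)C(C)C)cc(C)c1O)=C/CO | intermediate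
27 | (2Z)-5-[2-hydroxy-3-methyl-5-(triisopropylsilyloxy)phenyl]-3-methylpent-2-en-1-yl methyl carbonate | C/C(CCc1cc(O[Si](C(C)C)(C(C)C)C(C)C)cc(C)c1O)=C/COC(=O)OC | intermediate
28 | {[(2R)-2-ethenyl-2,8-dimethyl-3,4-dihydro-2H-chromen-6-yl]oxy}tri(propan-2-yl)silane | C=C[C@@]1(C)CCc2cc(O[Si](C(C)C)(C(C)C)C(C)C)cc(C)c2O1 | intermediate
29 | 9-{2-[(2S)-2,8-dimethyl-6-(triisopropylsilyloxy)-3,4-dihydro-2H-chromen-2-yl]ethyl}-9-borabicyclo[3.3.1]nonane | C1CC2CCCC(C1)B2CC[C@@]1(C)CCc2cc(O[Si](C(C)C)(C(C)C)C(C)C)cc(C)c2O1 | intermediate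
30 | bis-silyl ether of the target (ring A O-TBS, phenol O-TIPS) | C=C1CC[C@@H](O[Si](C)(C)C(C)(C)C)C(C)(C)[C@@H]1CC/C(C)=C/CC[C@@]1(C)CCc2cc(O[Si](C(C)C)(C(C)C)C(C)C)cc(C)c2O1 | intermediate
31 | (2S)-2-{(3E)-6-[(1R,3R)-3-hydroxy-2,2-dimethyl-6-methylidenecyclohexyl]-4-methylhex-3-en-1-yl}-2,8-dimethyl-3,4-dihydro-2H-chromen-6-ol | C=C1CC[C@@H](O)C(C)(C)[C@@H]1CC/C(C)=C/CC[C@@]1(C)CCc2cc(O)cc(C)c2O1 | target

Total step count: 20. Longest linear sequence: 13 steps (steps 1–11, 19 and 20).

Steps most likely to fail

Step 5. The step may suffer from: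
- weak enantioface discrimination in the alkene insertion;
- attack of the ketone oxygen on the palladium-activated alkyne;
- alkyne oligomerisation;
- β-hydride loss toward the ring methine;
- later migration of the exocyclic alkene.

The fallback sets out from 8 and comes back at 10. Enyne 8 would be cyclised without asymmetric induction under the established neutral conditions for 1,7-enynes (Pd2(dba)3·CHCl3, P(o-Tol)3, AcOH, toluene) to the racemic ketone F1. A Corey–Bakshi–Shibata reduction ((S)-2-methyl-oxazaborolidine, catecholborane, toluene, −78 °C) would then turn both antipodes into (1R)-carbinols. These are 10 and the cis alcohol F2, which are diastereomers and should separate on silica. Compound 10 re-enters at step 7.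

Step 6. Facial selectivity may be poor if a conformer with an axial side chain takes part, because equatorial attack on that conformer leads to the cis alcohol. The fallback sets out from 9 and comes back at 10, and it replaces substrate control by catalyst control. It is a Corey–Bakshi–Shibata reduction with the (S)-oxazaborolidine and catecholborane. This reagent does not touch the alkenes at low temperature. It distinguishes the CMe2 flank (large) from the CH2 flank (small) and should therefore deliver the (1R)-carbinol whatever the ring conformation.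

Step 2. Turnover at the hindered vinyl group may be sluggish, so that self-metathesis and double-bond isomerisation of the allyl ether take over. The fallback sets out from 2 and comes back at 4:
- ozonolysis (O3, CH2Cl2, −78 °C; Me2S) to the aldehyde F3;
- Wittig olefination with Ph3P=CHCHO (toluene, 80 °C) to the (E)-enal F4;
- Luche reduction (NaBH4, CeCl3·7H2O, MeOH), which leaves the Weinreb amide alone, to the allylic alcohol F5;
- silylation (TBSCl, imidazole, CH2Cl2) to 4.

Further compounds
F1 | step 5 | rac-3-[(E)-2-(tert-butyldimethylsilyloxy)ethenyl]-2,2-dimethyl-4-methylidenecyclohexan-1-one | C=C1CCC(=O)C(C)(C)C1/C=C/O[Si](C)(C)C(C)(C)C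
F2 | step 5 | (1R,3S)-3-[(E)-2-(tert-butyldimethylsilyloxy)ethenyl]-2,2-dimethyl-4-methylidenecyclohexan-1-ol | C=C1CC[C@@H](O)C(C)(C)[C@H]1/C=C/O[Si](C)(C)C(C)(C)C
F0 | step 6 | none | none
F3 | step 2 | N-methoxy-N,2,2-trimethyl-3-oxopropanamide | CON(C)C(=O)C(C)(C)C=O
F4 | step 2 | (3E)-N-methoxy-N,2,2-trimethyl-5-oxopent-3-enamide | CON(C)C(=O)C(C)(C)/C=C/C=O
F5 | step 2 | (3E)-5-hydroxy-N-methoxy-N,2,2-trimethylpent-3-enamide | CON(C)C(=O)C(C)(C)/C=C/CO
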